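Ring B (labdane numbering) is a cyclohexene whose C7=C8 double bond lies opposite the C5–C10 ring-fusion bond: a Diels–Alder retron. An enantioselective, oxazaborolidinium-catalysed [4+2] cycloaddition of a ring-A enal (C5=C10, its formyl group the future C10 methyl) with a vinyl dihydropyranone (diene C6=C7–C8=C9, the lactone masking the C17 hydroxyl and the C12 aldehyde) forms C5–C6 and C9–C10 in one operation and sets the quaternary C10 and C9. C5 and C6 are then relayed from C10: epimerisation through a C6 enone and hydride delivery anti to the angular methyl. The lactone is finally unravelled into the acetoxymethyl group and the dienyl side chain.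

Key step: step 5

Remark on numbering: labdane numbers are used throughout (ring A: C1–C5, C10; ring B: C5–C10; C17 on C8; C11–C16 side chain on C9; C18, C19 on C4; C20 on C10); β is the face of the bicycle that carries C20.

Assumption: the (S)-configured oxazaborolidinium catalyst is taken to leave open the Re face of the formyl-bearing carbon of enal 3 (usual model for α-substituted enals); if the sense is the reverse, the (R)-catalyst is used and nothing else changes.

Step 1
Reactants: 1 2,2-dimethylcyclohexan-1-one
Product: 2 2-bromo-3,3-dimethylcyclohex-1-ene-1-carbaldehyde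
Conditions: PBr3, DMF, CHCl3, 0 → 60 °C; then ice-water
Reagents that add atoms: N,N-dimethylformamide, CN(C)C=O (formyl carbon); phosphorus tribromide, BrP(Br)Br (bromine); water, O (aldehyde oxygen)
Why: Vilsmeier–Haack–Arnold bromoformylation should formylate the only enolisable α-carbon (future C10) and turn the carbonyl carbon (future C5) into the vinyl bromide; no stereocenter is formed.

Step 2
Reactants: 2 2-bromo-3,3-dimethylcyclohex-1-ene-1-carbaldehyde
Product: 3 3,3-dimethylcyclohex-1-ene-1-carbaldehyde
Conditions: Pd(OAc)2 (3 mol %), PPh3, HCO2H, Et3N, DMF, 60 °C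
Reagents that add atoms: none
Why: Palladium-catalysed formate hydrodehalogenation (oxidative addition of the activated β-bromo enal to zerovalent palladium, formate exchange, decarboxylation, reductive elimination) should give the enal without touching C=C or CHO; no stereocenter.

Step 3
Reactants: 4 but-3-enoic acid; 5 prop-2-yn-1-ol
Product: 6 prop-2-yn-1-yl but-3-enoate
Conditions: DCC, DMAP (2 mol %), CH2Cl2, 0 °C
Reagents that add atoms: none
Why: Steglich esterification at low temperature with little DMAP should avoid isomerisation of the β,γ-unsaturated acid to the crotonate; no stereocenter.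

Step 4
Reactants: 6 prop-2-yn-1-yl but-3-enoate
Product: 7 5-ethenyl-3,6-dihydro-2H-pyran-2-one
Conditions: second-generation Grubbs catalyst, (H2IMes)(PCy3)Cl2Ru=CHPh (5 mol %), ethylene (1 atm), CH2Cl2 (0.01 M), 40 °C
Reagents that add atoms: none
Why: Ring-closing enyne metathesis in the exo mode should close the six-membered lactone and leave a 1,3-diene whose C8=C9 bond is locked in the ring, so that C11 is fixed trans to the vinyl group; no stereocenter.

Step 5
Reactants: 3 3,3-dimethylcyclohex-1-ene-1-carbaldehyde; 7 5-ethenyl-3,6-dihydro-2H-pyran-2-one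
Product: 8 (5S,9R,10S)-20-oxo-13,14,15,16-tetranorlabd-7-en-12,17-olide with A/B cis (CHO on C10, H on C5 and C11 on C9 all β)
Conditions: (S)-1-(2-methylphenyl)-3,3-diphenyltetrahydro-1H,3H-pyrrolo[1,2-c][1,3,2]oxazaborole·HN(SO2CF3)2 (20 mol %), 7 (1.5 equiv), CH2Cl2, −40 → 0 °C
Reagents that add atoms: none
Why: The boron Lewis acid binds the formyl oxygen of 3 and a concerted, asynchronous [4+2] cycloaddition (closest known type: oxazaborolidinium-catalysed Diels–Alder reactions of α-substituted enals with 1-vinylcycloalkene dienes) joins the unsubstituted diene terminus C6 to the β-carbon C5 and the ring terminus C9 to the formyl-bearing C10. Ring B, the six-membered carbocycle, is closed in the cycloaddition mode, both σ bonds forming suprafacially on each partner. C10 is set by the catalyst, which should leave only the Re face of the formyl-bearing carbon open; C9 follows from the endo orientation of the formyl group, which places the lactone CH2 (C11, the outside substituent of the diene) cis to CHO; C5 follows from the cis ring alkene, so H5 is cis to CHO and is corrected in step 8. The step needs regioselectivity (C9 to C10) and endo selectivity: the first should come from the ortho preference of the substituted diene terminus for the carbonyl-bearing carbon and from the neopentyl β-carbon accepting only the CH2 terminus, the second from ring A with its gem-dimethyl group being unable to sit under the diene.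

Step 6
Reactants: 8 lactone aldehyde (A/B cis)
Product: 10 13,14,15,16-tetranor-5β-labd-7-en-12,17-olide (A/B cis; C10 methyl, H5 and C11 all β), via tosylhydrazone 9 (not isolated)
Conditions: TsNHNH2, EtOH, 50 °C; concentrate; catecholborane, CHCl3, 0 °C; then NaOAc·3H2O, 60 °C
Reagents that add atoms: none
Why: Caglioti-type deoxygenation (hydrazone formation, hydroboration of C=N, acetate-induced loss of sulfinate and N2) should turn the neopentyl aldehyde into the C10 methyl under conditions a lactone and a trisubstituted alkene survive; C10 has no α-hydrogen, so no stereocenter is touched.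

Step 7
Reactants: 10 cis-fused lactone
Product: 11 6-oxo-13,14,15,16-tetranor-5β-labd-7-en-12,17-olide (A/B cis)
Conditions: CrO3, 3,5-dimethylpyrazole, CH2Cl2, −20 °C
Reagents that add atoms: chromium trioxide, O=[Cr](=O)=O
Why: Allylic oxidation with the CrO3·3,5-dimethylpyrazole complex should go at C6, the only allylic CH2 next to the CH end of the trisubstituted alkene (C9–H is tertiary and hindered, C17 is deactivated by its acyloxy oxygen); no stereocenter changes.

Step 8
Reactants: 11 cis-fused enone lactone
Product: 12 6-oxo-13,14,15,16-tetranorlabd-7-en-12,17-olide (A/B trans, H5 α)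
Conditions: DBU, toluene, 80 °C
Reagents that add atoms: none
Why: Base-mediated epimerisation at C5 through the cross-conjugated dienolate should lead to the thermodynamically preferred trans-fused 4,4,10-trimethyl octalone with H5 anti to the angular methyl, while C9 should keep its pseudo-equatorial C11.

Step 9
Reactants: 12 trans-fused enone lactone
Product: 13 6β-hydroxy-13,14,15,16-tetranorlabd-7-en-12,17-olide
Conditions: NaBH4, CeCl3·7H2O, MeOH, −78 → −20 °C
Reagents that add atoms: none
Why: Luche 1,2-reduction: the β face of the C6 carbonyl is screened by the 1,3-diaxial C10 and C4 methyl groups, so hydride should enter from the α face and give the axial 6β-alcohol, the lactone surviving at low temperature.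

Step 10
Reactants: 13 hydroxy lactone
Product: 14 12,17-epoxy-13,14,15,16-tetranorlabd-7-ene-6β,12-diol (lactol, anomeric mixture)
Conditions: i-Bu2AlH (2.5 equiv), CH2Cl2, −78 °C; then H2O
Reagents that add atoms: none
Why: Low-temperature DIBAL reduction of a δ-lactone should stop at the aluminium hemiacetal (the free 6-OH consumes one equivalent); the new hemiacetal center is an anomeric mixture of no consequence.

Step 11
Reactants: 14 lactol
Product: 16 (12E)-6β,17-dihydroxy-15-norlabda-7,12-dien-14-al, via open-chain hydroxy aldehyde 15 (not isolated)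
Conditions: Ph3P=C(CH3)CHO, toluene, 90 °C
Reagents that add atoms: 2-(triphenylphosphoranylidene)propanal, CC(C=O)=P(c1ccccc1)(c1ccccc1)c1ccccc1
Why: Wittig reaction of the stabilised ylide with the open hydroxy-aldehyde form of the lactol should give the (E)-2-methyl enal (E selectivity of stabilised α-branched ylides) and release the C17 hydroxyl.

Step 12
Reactants: 16 enal diol
Product: 17 (12E)-labda-7,12,14-triene-6β,17-diol
Conditions: Ph3PCH3Br, KN(SiMe3)2, THF, 0 °C; then 16, −78 → 0 °C
Reagents that add atoms: methyltriphenylphosphonium bromide, C[P+](c1ccccc1)(c1ccccc1)c1ccccc1.[Br-]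
Why: Wittig methylenation with base-free ylide, which is not basic enough to deprotonate the hydroxyl groups and so should not trigger oxa-Michael closure onto the enal, completes the (E)-3-methylpenta-2,4-dienyl chain.

Step 13
Reactants: 17 triene diol
Product: 18 (5R,6S,9S,10S,12E)-labda-7,12,14-triene-6,17-diyl diacetate (6β-OAc)
Conditions: Ac2O, pyridine, DMAP (cat.), CH2Cl2, 23 → 40 °C
Reagents that add atoms: acetic anhydride, CC(=O)OC(C)=O
Why: DMAP-catalysed acetylation should esterify the primary allylic C17–OH and, with warming, the hindered axial 6β-OH; no stereocenter changes.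

Compound list

1 | 2,2-dimethylcyclohexan-1-one | CC1(C)CCCCC1=O | starting material
2 | 2-bromo-3,3-dimethylcyclohex-1-ene-1-carbaldehyde | O=CC1=C(Br)C(C)(C)CCC1 | intermediate
3 | 3,3-dimethylcyclohex-1-ene-1-carbaldehyde | O=CC1=CC(C)(C)CCC1 | intermediate
4 | but-3-enoic acid | C=CCC(=O)O | starting material
5 | prop-2-yn-1-ol | C#CCO | starting material
6 | prop-2-yn-1-yl but-3-enoate | C=CCC(=O)OCC#C | intermediate
7 | 5-ethenyl-3,6-dihydro-2H-pyran-2-one | C=CC1=CCC(=O)OC1 | intermediate
8 | (5S,9R,10S)-20-oxo-13,14,15,16-tetranorlabd-7-en-12,17-olide, A/B cis (CHO, H5, C11 all β) | O=C3C[C@@H]1C(CO3)=CC[C@H]2C(C)(C)CCC[C@@]12C=O | intermediate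
9 | C20 tosylhydrazone of 8 (C=N geometry not specified) | O=C3C[C@@H]1C(CO3)=CC[C@H]2C(C)(C)CCC[C@@]12C=NNS(=O)(=O)c4ccc(C)cc4 | intermediate
10 | 13,14,15,16-tetranor-5β-labd-7-en-12,17-olide, A/B cis | O=C3C[C@@H]1C(CO3)=CC[C@H]2C(C)(C)CCC[C@@]12C | intermediate
11 | 6-oxo-13,14,15,16-tetranor-5β-labd-7-en-12,17-olide, A/B cis | O=C3C[C@@H]1C(CO3)=CC(=O)[C@H]2C(C)(C)CCC[C@@]12C | intermediate
12 | 6-oxo-13,14,15,16-tetranorlabd-7-en-12,17-olide, A/B trans (H5 α) | O=C3C[C@@H]1C(CO3)=CC(=O)[C@@H]2C(C)(C)CCC[C@@]12C | intermediate
13 | 6β-hydroxy-13,14,15,16-tetranorlabd-7-en-12,17-olide | O=C3C[C@@H]1C(CO3)=C[C@H](O)[C@@H]2C(C)(C)CCC[C@@]12C | intermediate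
14 | 12,17-epoxy-13,14,15,16-tetranorlabd-7-ene-6β,12-diol (lactol, C12 anomers) | OC3C[C@@H]1C(CO3)=C[C@H](O)[C@@H]2C(C)(C)CCC[C@@]12C | intermediate
15 | 6β,17-dihydroxy-13,14,15,16-tetranorlabd-7-en-12-al | O=CC[C@@H]1C(CO)=C[C@H](O)[C@@H]2C(C)(C)CCC[C@@]12C | intermediate
16 | (12E)-6β,17-dihydroxy-15-norlabda-7,12-dien-14-al | O=C/C(C)=C/C[C@@H]1C(CO)=C[C@H](O)[C@@H]2C(C)(C)CCC[C@@]12C | intermediate
17 | (12E)-labda-7,12,14-triene-6β,17-diol | C=C/C(C)=C/C[C@@H]1C(CO)=C[C@H](O)[C@@H]2C(C)(C)CCC[C@@]12C | intermediate
18 | (5R,6S,9S,10S,12E)-labda-7,12,14-triene-6,17-diyl diacetate | C=C/C(C)=C/C[C@@H]1C(COC(C)=O)=C[C@H](OC(C)=O)[C@@H]2C(C)(C)CCC[C@@]12C | target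

Total step count: 13. Longest linear sequence: 11 steps (steps 1, 2, 5–13; the diene branch, steps 3, 4, 5–13, is equally long).

Steps most likely to fail

Step 5. The cycloaddition at the hindered, neopentyl-flanked enal may be slow, so that an uncatalysed or poorly organised pathway takes over and facial control is lost. The fallback sets out from 3 and 7 and replaces catalyst control by resolution. The cycloaddition is run with an achiral promoter (EtAlCl2, CH2Cl2, −20 °C) to give 8 together with its mirror image, ent-8 F1. Condensation of the mixture with (1R,2R)-N,N′-dimethyl-1,2-diphenylethane-1,2-diamine (MgSO4, CH2Cl2) should give two diastereomeric imidazolidines, aminal of 8 F2 and aminal of ent-8 F3, which are separated by chromatography. Hydrolysis of F2 (aqueous AcOH, THF) comes back to the route at 8.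

Step 7. Hydrogen abstraction at the tertiary allylic C9–H, or further oxidation, may compete with clean oxidation at C6. The fallback sets out from 10 and moves the oxygen in by rearrangement:
- epoxidation of C7=C8 (mCPBA, CH2Cl2) should give epoxide F4;
- opening at the less hindered C7 with sodium phenylselenide (EtOH) should give hydroxy selenide F5;
- H2O2 should give selenoxide F6, which eliminates in the flask toward C6 to tertiary allylic alcohol F7;
- Babler–Dauben oxidative 1,3-transposition with pyridinium chlorochromate, [C5H5NH][CrO3Cl], in CH2Cl2 comes back to the route at 11.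

The configurations at C7 and C8 in F4–F7 are immaterial, since both centers become sp2 again.

Step 8. Equilibration at the hindered C5–H may be slow or incomplete, or the extended enolate may scramble C9. The fallback sets out from 11 and sets C5 kinetically. Soft enolisation (Me3SiOTf, Et3N, CH2Cl2, 0 °C) should give the cross-conjugated silyl dienol ether F8. Protonation at −78 °C (HCl, THF–H2O) should then deliver the proton to C5 from the α face, anti to the angular methyl, and comes back to the route at 12.

Further compounds

F1 | step 5 | ent-8, enantiomer of lactone aldehyde 8 | O=C3C[C@H]1C(CO3)=CC[C@@H]2C(C)(C)CCC[C@]12C=O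
F2 | step 5 | aminal (1,3-dimethyl-4,5-diphenylimidazolidine, 4R,5R) of 8 | O=C3C[C@@H]1C(CO3)=CC[C@H]2C(C)(C)CCC[C@@]12C4N(C)[C@H](c5ccccc5)[C@@H](c5ccccc5)N4C
F3 | step 5 | aminal (1,3-dimethyl-4,5-diphenylimidazolidine, 4R,5R) of ent-8 | O=C3C[C@H]1C(CO3)=CC[C@@H]2C(C)(C)CCC[C@]12C4N(C)[C@H](c5ccccc5)[C@@H](c5ccccc5)N4C
F4 | step 7 | 7,8-epoxide of 10 (C7, C8 configuration not specified) | O=C3C[C@@H]1C4(CO3)OC4C[C@H]2C(C)(C)CCC[C@@]12C
F5 | step 7 | 8-hydroxy-7-(phenylselanyl) lactone (C7, C8 configuration not specified) | O=C3C[C@@H]1C(O)(CO3)C([Se]c4ccccc4)C[C@H]2C(C)(C)CCC[C@@]12C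
F6 | step 7 | selenoxide of F5 | O=C3C[C@@H]1C(O)(CO3)C([Se](=O)c4ccccc4)C[C@H]2C(C)(C)CCC[C@@]12C
F7 | step 7 | 8-hydroxy-6-ene lactone (tertiary allylic alcohol, C8 configuration not specified) | O=C3C[C@@H]1C(O)(CO3)C=C[C@H]2C(C)(C)CCC[C@@]12C
F8 | step 8 | 6-(trimethylsilyloxy)-5,7-diene lactone (silyl dienol ether of 11) | O=C3C[C@@H]1C(CO3)=CC(O[Si](C)(C)C)=C2C(C)(C)CCC[C@@]12C
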